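**Strategy.** Both prenyl-bearing carbons, C6 of ring A and C3' of ring B, are the only hydrogen-bearing ortho carbons of O5 and O2'; the other ortho carbons, C4a and C1', are quaternary. The two C–C bonds are therefore disconnected to O-allyl ethers. Heating 5,2'-bis(allyloxy)-7,4'-bis(methoxymethoxy)isoflavone should effect two aromatic Claisen rearrangements in one operation, forming C6–C1'' and C3'–C1''' and unmasking the 5- and 2'-hydroxyls, of which only the non-chelated 2'-OH is then methylated. The precursor is made from an isoflavone built with a methyl-masked B ring; the allyl groups become prenyl by cross-metathesis after MOM removal.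

Key step: step 5

**Remarks on the chemistry**
- The target has no stereocentre and no stereogenic double bond (each prenyl alkene carries two methyl groups). It is achiral, so no enantiocontrol is needed and the SMILES carry no stereodescriptors.
- The B ring goes through isoflavone construction as its dimethyl ether. A free 2'-hydroxyl could compete with the A-ring hydroxyl during ring closure and lead to benzofurans.
- The MOM ethers are removed before the metathesis. The acid then meets only monosubstituted allyl groups, not acid-sensitive ortho-prenylphenols.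
- In step 5 the order of the two shifts cannot be predicted and does not change the outcome. It is written with the 5-O-allyl ether moving first.

**Route**

Step 1
Reactants: 1 phloroglucinol, 2 2,4-dimethoxyphenylacetic acid
Product: 4 5,7-dihydroxy-2',4'-dimethoxyisoflavone, via deoxybenzoin 3 (not isolated)
Conditions: BF3·OEt2, 85 °C; then DMF, MsCl, 70 °C (one pot)
Reagents that add atoms: N,N-dimethylformamide, CN(C)C=O (its formyl carbon becomes C2)
Why: Friedel–Crafts C-acylation of phloroglucinol by the BF3-activated acid gives the deoxybenzoin, whose methylene carbon is formylated by the iminium reagent from DMF and MsCl (Vilsmeier-type) and then closes onto an ortho hydroxyl with loss of dimethylamine to form the pyranone ring, a known one-pot isoflavone synthesis in which the methylated B-ring oxygens cannot act as competing nucleophiles.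

Step 2
Reactants: 4 5,7-dihydroxy-2',4'-dimethoxyisoflavone
Product: 5 5,7,2',4'-tetrahydroxyisoflavone
Conditions: BBr3 (excess), CH2Cl2, −78 °C to rt; then H2O
Reagents that add atoms: none
Why: Lewis-acid ether cleavage (BBr3 demethylation), in which bromide attacks each O-methyl carbon of the aryloxy–boron complex in an SN2 step and the aryl borates hydrolyse on work-up, while the chromone core is inert.

Step 3
Reactants: 5 5,7,2',4'-tetrahydroxyisoflavone
Product: 6 5,2'-dihydroxy-7,4'-bis(methoxymethoxy)isoflavone
Conditions: MOMCl (2.1 equiv), K2CO3, acetone, 0 °C to rt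
Reagents that add atoms: chloromethyl methyl ether, COCCl
Why: Williamson-type O-alkylation with limiting MOMCl should take the two most acidic and least hindered phenols, O7 (vinylogous to the C4 carbonyl) and O4', because the 5-OH is chelated to O4 and the 2'-OH is both hydrogen bonded to O4 and shielded by the neighbouring C1'–C3 bond.

Step 4
Reactants: 6 5,2'-dihydroxy-7,4'-bis(methoxymethoxy)isoflavone, 7 allyl bromide
Product: 8 5,2'-bis(allyloxy)-7,4'-bis(methoxymethoxy)isoflavone
Conditions: allyl bromide (4 equiv), K2CO3, DMF, 60 °C
Reagents that add atoms: allyl bromide (7), C=CCBr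
Why: Williamson ether synthesis under more forcing conditions (polar aprotic solvent, excess halide, heat) overcomes the chelation of the 5-OH and alkylates the only two phenols that remain, so no selectivity is required.

Step 5
Reactants: 8 5,2'-bis(allyloxy)-7,4'-bis(methoxymethoxy)isoflavone
Product: 12 6,3'-diallyl-5,2'-dihydroxy-7,4'-bis(methoxymethoxy)isoflavone, via A-ring ortho-dienone 9 (not isolated), via 6-allyl-5-hydroxy mono-ether 10 (not isolated), via B-ring ortho-dienone 11 (not isolated)
Conditions: PhNEt2, 200 °C, sealed tube, Ar
Reagents that add atoms: none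
Why: Each aryl allyl ether undergoes a concerted suprafacial [3,3] sigmatropic shift through a chair-like six-membered transition state, in which the O–CH2 bond breaks while the terminal allyl carbon bonds to the ortho ring carbon, giving a cyclohexa-2,4-dienone that enolises to the phenol. The closest known reaction type is the thermal aromatic Claisen rearrangement of 5-allyloxychromones to 6-allyl-5-hydroxychromones and of ortho-substituted aryl allyl ethers to 2-allylphenols. No ring is closed and no stereocentre is created, since the sp3 carbons of the dienones (C6, C3') become aromatic again on tautomerisation. The step needs regioselectivity on both rings, and the substrate provides it: O5 is flanked by C6–H and the ring-fusion carbon C4a, O2' by C3'–H and the aryl-bearing carbon C1', so only the dienones formed at C6 and C3' can lose a proton and aromatise irreversibly, while a shift onto C4a or C1' is reversible. The MOM ethers on O7 and O4' cannot migrate and tolerate the neutral amine medium, which also buffers the new ortho-allylphenols against acid-catalysed cyclisation; both shifts are isomerisations, so nothing is split off.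

Step 6
Reactants: 12 6,3'-diallyl-5,2'-dihydroxy-7,4'-bis(methoxymethoxy)isoflavone
Product: 13 6,3'-diallyl-5-hydroxy-2'-methoxy-7,4'-bis(methoxymethoxy)isoflavone
Conditions: MeI (1.5 equiv), K2CO3, acetone, 40 °C
Reagents that add atoms: iodomethane, CI
Why: Williamson O-methylation under mild carbonate conditions should take the 2'-phenol only, because the 5-OH is held in a six-membered hydrogen bond to the C4 carbonyl and is flanked by the new 6-allyl group, and this chemoselective step also fixes the 2'-OMe/4'-OH pattern of the B ring.

Step 7
Reactants: 13 6,3'-diallyl-5-hydroxy-2'-methoxy-7,4'-bis(methoxymethoxy)isoflavone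
Product: 14 6,3'-diallyl-5,7,4'-trihydroxy-2'-methoxyisoflavone
Conditions: HCl (1 M in MeOH), 45 °C
Reagents that add atoms: none
Why: Acid-catalysed acetal exchange (MOM ether cleavage through the oxocarbenium ion, which methanol traps) frees the 7- and 4'-hydroxyls while both side chains are still monosubstituted allyl groups that cannot form a tertiary cation, so the acid-induced chroman cyclisation typical of ortho-prenylphenols is avoided.

Step 8
Reactants: 14 6,3'-diallyl-5,7,4'-trihydroxy-2'-methoxyisoflavone, 15 2-methyl-2-butene
Product: 16 2'-methoxylupalbigenin (5,7,4'-trihydroxy-2'-methoxy-6,3'-bis(3-methylbut-2-enyl)isoflavone)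
Conditions: Grubbs II (10 mol%), 2-methyl-2-butene/CH2Cl2 (1:1), 40 °C, sealed tube
Reagents that add atoms: 2-methyl-2-butene (15), CC=C(C)C
Why: Ruthenium-catalysed olefin cross-metathesis of the two terminal alkenes with a large excess of 2-methyl-2-butene transfers an isopropylidene unit to each and releases propene, the NHC–ruthenium catalyst tolerates free phenols, and the new trisubstituted alkenes carry two identical methyl groups so that no E/Z question arises.

**Compound list**

1 | phloroglucinol | Oc1cc(O)cc(O)c1 | starting material
2 | 2,4-dimethoxyphenylacetic acid | COc1ccc(CC(=O)O)c(OC)c1 | starting material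
3 | 2-(2,4-dimethoxyphenyl)-1-(2,4,6-trihydroxyphenyl)ethan-1-one (deoxybenzoin) | COc1ccc(CC(=O)c2c(O)cc(O)cc2O)c(OC)c1 | intermediate (not isolated)
4 | 5,7-dihydroxy-2',4'-dimethoxyisoflavone | COc1ccc(-c2coc3cc(O)cc(O)c3c2=O)c(OC)c1 | intermediate
5 | 5,7,2',4'-tetrahydroxyisoflavone | Oc1ccc(-c2coc3cc(O)cc(O)c3c2=O)c(O)c1 | intermediate
6 | 5,2'-dihydroxy-7,4'-bis(methoxymethoxy)isoflavone | COCOc1ccc(-c2coc3cc(OCOC)cc(O)c3c2=O)c(O)c1 | intermediate
7 | allyl bromide | C=CCBr | starting material
8 | 5,2'-bis(allyloxy)-7,4'-bis(methoxymethoxy)isoflavone | C=CCOc1cc(OCOC)ccc1-c1coc2cc(OCOC)cc(OCC=C)c2c1=O | intermediate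
9 | A-ring ortho-dienone: 6-allyl-3-[2-(allyloxy)-4-(methoxymethoxy)phenyl]-7-(methoxymethoxy)-6H-chromene-4,5-dione (transient sp3 C6, racemic) | C=CCOc1cc(OCOC)ccc1C1=COC2=C(C1=O)C(=O)C(CC=C)C(OCOC)=C2 | intermediate (not isolated)
10 | 6-allyl-2'-(allyloxy)-5-hydroxy-7,4'-bis(methoxymethoxy)isoflavone | C=CCOc1cc(OCOC)ccc1-c1coc2cc(OCOC)c(CC=C)c(O)c2c1=O | intermediate (not isolated)
11 | B-ring ortho-dienone: 6-allyl-3-[3-allyl-4-(methoxymethoxy)-2-oxocyclohexa-4,6-dien-1-yl]-5-hydroxy-7-(methoxymethoxy)chromen-4-one (transient sp3 C3', racemic) | C=CCC1C(OCOC)=CC=C(c2coc3cc(OCOC)c(CC=C)c(O)c3c2=O)C1=O | intermediate (not isolated)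
12 | 6,3'-diallyl-5,2'-dihydroxy-7,4'-bis(methoxymethoxy)isoflavone | C=CCc1c(OCOC)ccc(-c2coc3cc(OCOC)c(CC=C)c(O)c3c2=O)c1O | intermediate
13 | 6,3'-diallyl-5-hydroxy-2'-methoxy-7,4'-bis(methoxymethoxy)isoflavone | C=CCc1c(OCOC)ccc(-c2coc3cc(OCOC)c(CC=C)c(O)c3c2=O)c1OC | intermediate
14 | 6,3'-diallyl-5,7,4'-trihydroxy-2'-methoxyisoflavone | C=CCc1c(O)ccc(-c2coc3cc(O)c(CC=C)c(O)c3c2=O)c1OC | intermediate
15 | 2-methyl-2-butene | CC=C(C)C | starting material
16 | 2'-methoxylupalbigenin | COc1c(-c2coc3cc(O)c(CC=C(C)C)c(O)c3c2=O)ccc(O)c1CC=C(C)C | target

**Step count and risks**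

Total step count: 8. Longest linear sequence: 8 steps (1 and 2 to 16).

Steps most likely to fail:

Step 5. The unactivated B-ring ether needs a temperature at which the A-ring allyl group can leak to C8 (shift onto C4a followed by a Cope shift). At that temperature the new ortho-allylphenols may also cyclise or the MOM ethers erode, so conversion and regiochemical purity may both suffer. The fallback sets out from 8 and decouples the two events. Eu(fod)3 (10 mol%) in CHCl3 at 60–70 °C coordinates the O4/O5 pair and catalyses only the A-ring shift, so the mono-ether 10 is now isolated. The single remaining B-ring rearrangement is then run on 10 by short microwave heating in N,N-diethylaniline, which returns to the route at 12. This fallback makes no new compound (F0).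

Step 3. Discrimination between O4' and O2' may be insufficient, or over-alkylation may occur, during the twofold MOM protection. An allyl group would then end up on O4' and misdirect the B-ring rearrangement. The fallback sets out from 5 and lets steric demand decide. TIPSCl (2.2 equiv) and imidazole in DMF should silylate only the unhindered O7 and O4' to give 7,4'-bis(triisopropylsilyloxy)-5,2'-dihydroxyisoflavone F1. Mitsunobu etherification (allyl alcohol, PPh3, DIAD, THF) needs no base and therefore spares aryl silyl ethers; it gives 5,2'-bis(allyloxy)-7,4'-bis(triisopropylsilyloxy)isoflavone F2. TBAF buffered with AcOH gives 5,2'-bis(allyloxy)-7,4'-dihydroxyisoflavone F3, in which only O7 and O4' are free. MOMCl and DIPEA in CH2Cl2 then return to the route at 8, bypassing 6.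

Step 8. The free phenols may limit solubility in the olefin-rich medium or slow the catalyst. The twofold metathesis could then stall at mono-prenylated material, or ruthenium hydrides could isomerise allyl to propenyl groups. The fallback sets out from 14 and caps O7 and O4' (Ac2O, pyridine, 0 °C to rt; the chelated 5-OH is expected to stay free) to give 7,4'-diacetoxy-6,3'-diallyl-5-hydroxy-2'-methoxyisoflavone F4. Cross-metathesis with 15 on this soluble diester gives 7,4'-diacetoxy-5-hydroxy-2'-methoxy-6,3'-diprenylisoflavone F5. K2CO3 in MeOH at rt, which is harmless to prenyl groups, removes the acetates and arrives at 16.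

**Further compounds**

F0 | step 5 | none | none
F1 | step 3 | 7,4'-bis(triisopropylsilyloxy)-5,2'-dihydroxyisoflavone | Oc1cc(O[Si](C(C)C)(C(C)C)C(C)C)ccc1-c1coc2cc(O[Si](C(C)C)(C(C)C)C(C)C)cc(O)c2c1=O
F2 | step 3 | 5,2'-bis(allyloxy)-7,4'-bis(triisopropylsilyloxy)isoflavone | C=CCOc1cc(O[Si](C(C)C)(C(C)C)C(C)C)ccc1-c1coc2cc(O[Si](C(C)C)(C(C)C)C(C)C)cc(OCC=C)c2c1=O
F3 | step 3 | 5,2'-bis(allyloxy)-7,4'-dihydroxyisoflavone | C=CCOc1cc(O)ccc1-c1coc2cc(O)cc(OCC=C)c2c1=O
F4 | step 8 | 7,4'-diacetoxy-6,3'-diallyl-5-hydroxy-2'-methoxyisoflavone | C=CCc1c(OC(C)=O)ccc(-c2coc3cc(OC(C)=O)c(CC=C)c(O)c3c2=O)c1OC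
F5 | step 8 | 7,4'-diacetoxy-5-hydroxy-2'-methoxy-6,3'-diprenylisoflavone | COc1c(-c2coc3cc(OC(C)=O)c(CC=C(C)C)c(O)c3c2=O)ccc(OC(C)=O)c1CC=C(C)C
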